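**Plan**
- Ring B is a pentasubstituted benzene. Its C2' and C5' oxygens are para, C6' carries only H and C1' holds chroman C3. This is the 4-alkoxyphenol pattern that a terminal alkyne, an alkenyl(alkoxy)carbene and one CO assemble.
- Retrosynthesis: remove the 7-O and 3'-O benzyl groups and the 2'-O-methyl group. Then cut C1'–C2', C2'–C3' and C5'–C6' to a (3S)-3-ethynylchroman and a chromium carbene complex carrying C3'–C4'–C5' with three distinct oxygens (OBn, OMe, OMe).
- The alkyne goes back through the C3 aldehyde and alcohol to a chroman-3-carboxylic acid. That acid comes from a 2H-chromene-3-carboxylic acid, and cutting O1–C2 and C3–C4 leads to a salicylaldehyde plus acrolein.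
- Forward order: ring A is bought as 2-methoxyresorcinol, pyran ring C is closed second, and ring B is built last on the finished chiral chroman.
- The only stereocentre, C3, comes from ruthenium-catalysed asymmetric hydrogenation of C3=C4 and is a bystander afterwards.

Key step: step 13

Assumption: the sense of induction in step 5 is inferred from tiglic acid, whose trisubstituted acrylic acid geometry the chromene acid shares; if the (S)-ligand favours the (3S)-acid, the (R)-ligand is used and nothing else changes.
Remark: the C3' oxygen travels as a benzyl ether because, unlike a silyl ether, it cannot shift to the neighbouring 2'-phenoxide during O-methylation; it also makes the carbene complex a stable vinylogous ester and leaves together with the 7-O-benzyl group.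

Step 1
Reactants: 1 2-methoxyresorcinol
Product: 3 2,4-dihydroxy-3-methoxybenzaldehyde, via aryl iminium dichlorophosphate 2 (not isolated)
Conditions: POCl3, DMF, MeCN, −15 °C → rt; then H2O, 50 °C
Reagents that add atoms: N,N-dimethylformamide, CN(C)C=O; water, O
Why: Vilsmeier–Haack formylation; the two activated ring positions (C4 and C6) are equivalent by symmetry, so one regioisomer can form, and the iminium salt deactivates the ring against a second attack.

Step 2
Reactants: 3 2,4-dihydroxy-3-methoxybenzaldehyde
Product: 4 4-(benzyloxy)-2-hydroxy-3-methoxybenzaldehyde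
Conditions: BnBr (1.05 equiv), NaHCO3, MeCN, 70 °C
Reagents that add atoms: benzyl bromide, BrCc1ccccc1
Why: Regioselective Williamson etherification; the 2-OH is hydrogen-bonded to the aldehyde and stays protonated under hydrogen carbonate, so only the more acidic 4-OH para to CHO should be benzylated.

Step 3
Reactants: 4 4-(benzyloxy)-2-hydroxy-3-methoxybenzaldehyde; 5 acrolein
Product: 6 7-(benzyloxy)-8-methoxy-2H-chromene-3-carbaldehyde
Conditions: K2CO3, 1,4-dioxane, reflux
Reagents that add atoms: none
Why: Domino oxa-Michael addition and intramolecular aldol condensation of a salicylaldehyde with acrolein, a standard entry to 2H-chromene-3-carbaldehydes that forms O1–C2 and C3=C4 and closes ring C.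

Step 4
Reactants: 6 7-(benzyloxy)-8-methoxy-2H-chromene-3-carbaldehyde
Product: 7 7-(benzyloxy)-8-methoxy-2H-chromene-3-carboxylic acid
Conditions: NaClO2, NaH2PO4, 2-methylbut-2-ene, t-BuOH/H2O, rt
Reagents that add atoms: sodium chlorite, [Na+].[O-]Cl=O
Why: Pinnick oxidation converts the enal into the acid without touching C3=C4, and the alkene scavenger keeps hypochlorous acid away from the electron-rich ring A.

Step 5
Reactants: 7 7-(benzyloxy)-8-methoxy-2H-chromene-3-carboxylic acid
Product: 8 (3R)-7-(benzyloxy)-8-methoxychromane-3-carboxylic acid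
Conditions: Ru(OAc)2[(S)-H8-BINAP] (1 mol %), H2 (30 bar), MeOH, 40 °C
Reagents that add atoms: none
Why: Noyori asymmetric hydrogenation of an α,β-unsaturated carboxylic acid; the substrate binds ruthenium as its carboxylate and the chiral diphosphine directs H2 to one face of C3=C4, which sets C3 as R, while the homogeneous catalyst leaves the benzyl ether alone.

Step 6
Reactants: 8 (3R)-7-(benzyloxy)-8-methoxychromane-3-carboxylic acid
Product: 9 [(3S)-7-(benzyloxy)-8-methoxychroman-3-yl]methanol
Conditions: BH3·THF, THF, 0 °C → rt; then H2O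
Reagents that add atoms: none
Why: Chemoselective borane reduction of a carboxylic acid via the acyloxyborane, run without base so that C3 keeps its configuration (the descriptor becomes S only because CH2OH ranks below C2).

Step 7
Reactants: 9 [(3S)-7-(benzyloxy)-8-methoxychroman-3-yl]methanol
Product: 10 (3R)-7-(benzyloxy)-8-methoxychromane-3-carbaldehyde
Conditions: Dess–Martin periodinane, CH2Cl2, 0 °C → rt
Reagents that add atoms: none
Why: Dess–Martin oxidation stops at the aldehyde under non-basic conditions, which protects the now enolisable C3 centre (descriptor R because CHO outranks C2).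

Step 8
Reactants: 10 (3R)-7-(benzyloxy)-8-methoxychromane-3-carbaldehyde
Product: 11 (3S)-7-(benzyloxy)-3-ethynyl-8-methoxychromane
Conditions: dimethyl (1-diazo-2-oxopropyl)phosphonate, K2CO3, MeOH, 0 °C → rt
Reagents that add atoms: dimethyl (1-diazo-2-oxopropyl)phosphonate, COP(=O)(OC)C(=[N+]=[N-])C(C)=O
Why: Ohira–Bestmann variant of the Seyferth–Gilbert homologation; the diazomethylphosphonate anion freed by methanolysis adds to the aldehyde, and loss of phosphate and N2 with a 1,2-shift gives the terminal alkyne under conditions that α-branched β-alkoxy aldehydes normally survive without epimerisation.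

Step 9
Reactants: 12 methyl methoxyacetate; 13 methyl formate
Product: 15 methyl (2Z)-3-(benzyloxy)-2-methoxyprop-2-enoate, via sodium formyl enolate 14 (not isolated)
Conditions: NaH, THF, 0 °C → rt; then BnBr, DMF, rt
Reagents that add atoms: benzyl bromide, BrCc1ccccc1
Why: Crossed Claisen condensation with a non-enolisable formate, then O-alkylation of the sodium enolate in a dipolar aprotic medium as practised for β-alkoxyacrylates, the less crowded Z isomer (OBn anti to the ester) being expected.

Step 10
Reactants: 15 methyl (2Z)-3-(benzyloxy)-2-methoxyprop-2-enoate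
Product: 16 (2Z)-3-(benzyloxy)-2-methoxyprop-2-enoic acid
Conditions: LiOH, THF/H2O, rt; then 1 M HCl to pH 3, 0 °C
Reagents that add atoms: lithium hydroxide, [Li+].[OH-]
Why: Ordinary ester saponification; the β-alkoxyacrylate is a vinylogous carbonate and should withstand hydroxide at room temperature and a brief mild acidification.

Step 11
Reactants: 16 (2Z)-3-(benzyloxy)-2-methoxyprop-2-enoic acid
Product: 17 (2Z)-3-(benzyloxy)-2-methoxyprop-2-enoyl chloride
Conditions: (COCl)2, DMF (cat.), CH2Cl2, 0 °C → rt; concentrated and used crude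
Reagents that add atoms: oxalyl chloride, O=C(Cl)C(=O)Cl
Why: Acid chloride formation through the catalytic chloroiminium species, a reaction type established for 3-alkoxyacryloyl chlorides, which are isolable reagents.

Step 12
Reactants: 17 (2Z)-3-(benzyloxy)-2-methoxyprop-2-enoyl chloride; 18 chromium hexacarbonyl
Product: 21 pentacarbonyl[(2Z)-3-(benzyloxy)-1,2-dimethoxyprop-2-en-1-ylidene]chromium, via disodium pentacarbonylchromate 19 (not isolated), via sodium acylpentacarbonylchromate 20 (not isolated)
Conditions: 18, NaC10H8 (2.1 equiv), THF, −78 → 0 °C; 17, −78 → 0 °C; solvent change to CH2Cl2, MeOTf, 0 °C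
Reagents that add atoms: methyl trifluoromethanesulfonate, COS(=O)(=O)C(F)(F)F
Why: Acid chloride variant of the Fischer carbene synthesis; the pentacarbonylchromate dianion is acylated at the metal and the acylate is O-methylated by a hard electrophile, which avoids a β-alkoxyvinyllithium that could lose alkoxide or be deprotonated at the benzylic position.

Step 13
Reactants: 11 (3S)-7-(benzyloxy)-3-ethynyl-8-methoxychromane; 21 pentacarbonyl[(2Z)-3-(benzyloxy)-1,2-dimethoxyprop-2-en-1-ylidene]chromium
Product: 23 2-(benzyloxy)-6-[(3S)-7-(benzyloxy)-8-methoxychroman-3-yl]-3,4-dimethoxyphenol, via tricarbonylchromium arene complex 22 (not isolated)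
Conditions: 21 (1.3 equiv), THF (0.2 M), 60 °C, Ar; then CO (50 bar), 70 °C
Reagents that add atoms: none
Why: Heating expels a cis CO ligand from 21, the alkyne of 11 binds and inserts with its CH terminus bonding to the carbene carbon (C5'–C6'), a CO ligand migrates onto the new vinylcarbene carbon to give a chromium-bound dienylketene (C1'–C2'), and this closes onto the benzyloxy-bearing alkene terminus (C2'–C3') and enolises to the phenol, held as complex 22. The reaction type is the Dötz benzannulation of alkenyl(alkoxy)carbene chromium complexes with terminal alkynes; oxygen on the α-carbon is tolerated in that class (dihydropyranyl and 2-furyl complexes), and the extra β-alkoxy group is the one variable without a direct model. Ring B, the only ring closed, arises as a six-membered carbocycle by 6π-electrocyclisation of the dienylketene, a [3+2+1] assembly overall. No stereocentre is created, and C3 is only a spectator because its propargylic C–H meets neither base nor acid. Two selectivities are needed: alkyne regiochemistry, secured sterically because the bulky secondary chromanyl group stays away from the carbene carbon and ends beside the CO-derived C2', and CO uptake rather than five-ring closure, favoured by chromium, an O-alkyl carbene, an alkenyl rather than aryl complex, H rather than OBn lying cis to the carbene carbon in the Z-alkene, and a concentrated ethereal solution. CO pressure then displaces the arene from zerovalent chromium without an oxidant, so that the electron-rich hydroquinone monoether is not carried on to the quinone and Cr(CO)6 is recovered.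

Step 14
Reactants: 23 2-(benzyloxy)-6-[(3S)-7-(benzyloxy)-8-methoxychroman-3-yl]-3,4-dimethoxyphenol
Product: 24 (3S)-7-(benzyloxy)-3-[3-(benzyloxy)-2,4,5-trimethoxyphenyl]-8-methoxychromane
Conditions: MeI, K2CO3, DMF, rt, Ar
Reagents that add atoms: iodomethane, CI
Why: Williamson etherification of the only free phenol, with no migrating group on the neighbouring oxygen, so the 2'-OMe/3'-OBn assignment made in the annulation is kept.

Step 15
Reactants: 24 (3S)-7-(benzyloxy)-3-[3-(benzyloxy)-2,4,5-trimethoxyphenyl]-8-methoxychromane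
Product: 25 (3S)-3-(3-hydroxy-2,4,5-trimethoxyphenyl)-8-methoxychroman-7-ol
Conditions: H2 (1 atm), Pd/C (10 wt %), EtOAc/MeOH, rt
Reagents that add atoms: none
Why: Catalytic hydrogenolysis cleaves both benzyl aryl ethers at once, and since the chroman has no benzylic C–O bond, ring C and the C3 centre should be untouched.

**Compound list**
1 | 2-methoxyresorcinol | COc1c(O)cccc1O | starting material
2 | [(2,4-dihydroxy-3-methoxyphenyl)methylidene]dimethyliminium dichlorophosphate | C[N+](C)=Cc1ccc(O)c(OC)c1O.[O-]P(Cl)(Cl)=O | intermediate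
3 | 2,4-dihydroxy-3-methoxybenzaldehyde | O=Cc1ccc(O)c(OC)c1O | intermediate
4 | 4-(benzyloxy)-2-hydroxy-3-methoxybenzaldehyde | O=Cc1ccc(OCc2ccccc2)c(OC)c1O | intermediate
5 | acrolein | C=CC=O | starting material
6 | 7-(benzyloxy)-8-methoxy-2H-chromene-3-carbaldehyde | O=CC1=Cc2ccc(OCc3ccccc3)c(OC)c2OC1 | intermediate
7 | 7-(benzyloxy)-8-methoxy-2H-chromene-3-carboxylic acid | OC(=O)C1=Cc2ccc(OCc3ccccc3)c(OC)c2OC1 | intermediate
8 | (3R)-7-(benzyloxy)-8-methoxychromane-3-carboxylic acid | OC(=O)[C@H]1COc2c(ccc(OCc3ccccc3)c2OC)C1 | intermediate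
9 | [(3S)-7-(benzyloxy)-8-methoxychroman-3-yl]methanol | OC[C@H]1COc2c(ccc(OCc3ccccc3)c2OC)C1 | intermediate
10 | (3R)-7-(benzyloxy)-8-methoxychromane-3-carbaldehyde | O=C[C@H]1COc2c(ccc(OCc3ccccc3)c2OC)C1 | intermediate
11 | (3S)-7-(benzyloxy)-3-ethynyl-8-methoxychromane | C#C[C@H]1COc2c(ccc(OCc3ccccc3)c2OC)C1 | intermediate
12 | methyl methoxyacetate | COCC(=O)OC | starting material
13 | methyl formate | COC=O | starting material
14 | sodium 2,3-dimethoxy-3-oxoprop-1-en-1-olate (configurationally labile) | COC(=C[O-])C(=O)OC.[Na+] | intermediate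
15 | methyl (2Z)-3-(benzyloxy)-2-methoxyprop-2-enoate | CO/C(=C\OCc1ccccc1)C(=O)OC | intermediate
16 | (2Z)-3-(benzyloxy)-2-methoxyprop-2-enoic acid | CO/C(=C\OCc1ccccc1)C(=O)O | intermediate
17 | (2Z)-3-(benzyloxy)-2-methoxyprop-2-enoyl chloride | CO/C(=C\OCc1ccccc1)C(=O)Cl | intermediate
18 | chromium hexacarbonyl | O=C=[Cr](=C=O)(=C=O)(=C=O)(=C=O)=C=O | starting material
19 | disodium pentacarbonylchromate | [Na+].[Na+].O=C=[Cr-2](=C=O)(=C=O)(=C=O)=C=O | intermediate
20 | sodium pentacarbonyl[(2Z)-3-(benzyloxy)-2-methoxyprop-2-enoyl]chromate | CO/C(=C\OCc1ccccc1)C([O-])=[Cr](=C=O)(=C=O)(=C=O)(=C=O)=C=O.[Na+] | intermediate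
21 | pentacarbonyl[(2Z)-3-(benzyloxy)-1,2-dimethoxyprop-2-en-1-ylidene]chromium | CO/C(=C\OCc1ccccc1)C(OC)=[Cr](=C=O)(=C=O)(=C=O)(=C=O)=C=O | intermediate
22 | tricarbonylchromium complex of 23, metal η6-bound to ring B (the η6 bond is not drawn) | COc1cc([C@H]2COc3c(ccc(OCc4ccccc4)c3OC)C2)c(O)c(OCc2ccccc2)c1OC.O=C=[Cr](=C=O)=C=O | intermediate
23 | 2-(benzyloxy)-6-[(3S)-7-(benzyloxy)-8-methoxychroman-3-yl]-3,4-dimethoxyphenol | COc1cc([C@H]2COc3c(ccc(OCc4ccccc4)c3OC)C2)c(O)c(OCc2ccccc2)c1OC | intermediate
24 | (3S)-7-(benzyloxy)-3-[3-(benzyloxy)-2,4,5-trimethoxyphenyl]-8-methoxychromane | COc1cc([C@H]2COc3c(ccc(OCc4ccccc4)c3OC)C2)c(OC)c(OCc2ccccc2)c1OC | intermediate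
25 | (3S)-3-(3-hydroxy-2,4,5-trimethoxyphenyl)-8-methoxychroman-7-ol | COc1cc([C@H]2COc3c(ccc(O)c3OC)C2)c(OC)c(O)c1OC | target

Total step count: 15. Longest linear sequence: 11 (steps 1–8, then 13–15).

**Steps most likely to fail**

**Step 13.**
- Risk: the two oxygen donors on the alkenyl unit enrich chromium and may slow the CO dissociation that opens the reaction. The β-alkoxy group may also steer the vinylcarbene intermediate into five-membered ring closure without CO uptake.
- Fallback idea: keep the annulation, but take the C3' oxygen out of it and install it afterwards by phenol-directed chemistry.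
- Carbene partner, setting out from 11 and 18: methyl vinyl ether is α-lithiated (t-BuLi, THF, −78 → 0 °C) to 1-methoxyvinyllithium F1. Addition to 18 gives lithium pentacarbonyl(2-methoxyprop-2-enoyl)chromate F2. MeOTf then gives pentacarbonyl(1,2-dimethoxyprop-2-en-1-ylidene)chromium F3, an α-alkoxyalkenyl complex of the well-behaved type.
- Annulation: benzannulation with 11 under the conditions of step 13 should pass through the tricarbonylchromium arene complex F4 to 2-[(3S)-7-(benzyloxy)-8-methoxychroman-3-yl]-4,5-dimethoxyphenol F5. In this phenol C3' is the only free position ortho to the hydroxyl group.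
- Installing the C3' oxygen: Casnati–Skattebøl ortho-formylation (MgCl2, Et3N, paraformaldehyde, MeCN, reflux) gives 3-[(3S)-7-(benzyloxy)-8-methoxychroman-3-yl]-2-hydroxy-5,6-dimethoxybenzaldehyde F6. MeI/K2CO3 gives 3-[(3S)-7-(benzyloxy)-8-methoxychroman-3-yl]-2,5,6-trimethoxybenzaldehyde F7. Baeyer–Villiger oxidation with mCPBA gives 3-[(3S)-7-(benzyloxy)-8-methoxychroman-3-yl]-2,5,6-trimethoxyphenyl formate F8. K2CO3 (cat.)/MeOH frees 3-[(3S)-7-(benzyloxy)-8-methoxychroman-3-yl]-2,5,6-trimethoxyphenol F9.
- Return: hydrogenolysis of the one benzyl ether under the conditions of step 15 brings the sequence back to the route at 25.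

**Step 12.**
- Risk: the chromate dianion is a strong reductant. Electron transfer to the acid chloride, or attack at the β-carbon with loss of benzyloxide, may outrun acylation at the carbonyl group.
- Fallback idea: reverse the polarity and use the classical organolithium entry to Fischer carbene complexes.
- Sequence, setting out from 16 and 18: Hunsdiecker-type bromodecarboxylation (NBS, Et3N cat., CH2Cl2, rt), which the β-oxygen donor should favour, gives {[(E)-2-bromo-2-methoxyethenyl]oxymethyl}benzene F10. Bromine–lithium exchange (t-BuLi, 2 equiv, Et2O, −78 °C), faster than benzylic deprotonation, gives (Z)-2-(benzyloxy)-1-methoxyvinyllithium F11. This belongs to the 1,2-dialkoxyvinyllithium family known from lithiated 1,4-dioxene. Addition to 18 gives lithium pentacarbonyl[(2Z)-3-(benzyloxy)-2-methoxyprop-2-enoyl]chromate F12.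
- Return: MeOTf returns to the route at 21.

**Step 8.**
- Risk: carbonate in methanol may erode the configurational purity of 10 before the homologation is complete. This could happen through enolisation, or through reversible β-elimination of the ring phenoxide followed by reclosure.
- Fallback idea: the Corey–Fuchs sequence, whose olefination runs without base.
- Sequence, setting out from 10: CBr4/PPh3 (CH2Cl2, 0 °C) gives (3S)-7-(benzyloxy)-3-(2,2-dibromoethenyl)-8-methoxychromane F13, in which the C3–H is no longer acidic. n-BuLi (2.1 equiv, THF, −78 °C) gives lithium [(3S)-7-(benzyloxy)-8-methoxychroman-3-yl]acetylide F14 by Fritsch–Buttenberg–Wiechell rearrangement.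
- Return: aqueous quench returns to the route at 11.

**Further compounds**
F1 | step 13 | 1-methoxyvinyllithium | [Li]C(=C)OC
F2 | step 13 | lithium pentacarbonyl(2-methoxyprop-2-enoyl)chromate | C=C(OC)C([O-])=[Cr](=C=O)(=C=O)(=C=O)(=C=O)=C=O.[Li+]
F3 | step 13 | pentacarbonyl(1,2-dimethoxyprop-2-en-1-ylidene)chromium | C=C(OC)C(OC)=[Cr](=C=O)(=C=O)(=C=O)(=C=O)=C=O
F4 | step 13 | tricarbonylchromium complex of F5, metal η6-bound to ring B (the η6 bond is not drawn) | COc1cc(O)c([C@H]2COc3c(ccc(OCc4ccccc4)c3OC)C2)cc1OC.O=C=[Cr](=C=O)=C=O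
F5 | step 13 | 2-[(3S)-7-(benzyloxy)-8-methoxychroman-3-yl]-4,5-dimethoxyphenol | COc1cc(O)c([C@H]2COc3c(ccc(OCc4ccccc4)c3OC)C2)cc1OC
F6 | step 13 | 3-[(3S)-7-(benzyloxy)-8-methoxychroman-3-yl]-2-hydroxy-5,6-dimethoxybenzaldehyde | COc1cc([C@H]2COc3c(ccc(OCc4ccccc4)c3OC)C2)c(O)c(C=O)c1OC
F7 | step 13 | 3-[(3S)-7-(benzyloxy)-8-methoxychroman-3-yl]-2,5,6-trimethoxybenzaldehyde | COc1cc([C@H]2COc3c(ccc(OCc4ccccc4)c3OC)C2)c(OC)c(C=O)c1OC
F8 | step 13 | 3-[(3S)-7-(benzyloxy)-8-methoxychroman-3-yl]-2,5,6-trimethoxyphenyl formate | COc1cc([C@H]2COc3c(ccc(OCc4ccccc4)c3OC)C2)c(OC)c(OC=O)c1OC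
F9 | step 13 | 3-[(3S)-7-(benzyloxy)-8-methoxychroman-3-yl]-2,5,6-trimethoxyphenol | COc1cc([C@H]2COc3c(ccc(OCc4ccccc4)c3OC)C2)c(OC)c(O)c1OC
F10 | step 12 | {[(E)-2-bromo-2-methoxyethenyl]oxymethyl}benzene | CO/C(Br)=C\OCc1ccccc1
F11 | step 12 | (Z)-2-(benzyloxy)-1-methoxyvinyllithium | CO/C([Li])=C\OCc1ccccc1
F12 | step 12 | lithium pentacarbonyl[(2Z)-3-(benzyloxy)-2-methoxyprop-2-enoyl]chromate | CO/C(=C\OCc1ccccc1)C([O-])=[Cr](=C=O)(=C=O)(=C=O)(=C=O)=C=O.[Li+]
F13 | step 8 | (3S)-7-(benzyloxy)-3-(2,2-dibromoethenyl)-8-methoxychromane | BrC(Br)=C[C@H]1COc2c(ccc(OCc3ccccc3)c2OC)C1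
F14 | step 8 | lithium [(3S)-7-(benzyloxy)-8-methoxychroman-3-yl]acetylide | [Li]C#C[C@H]1COc2c(ccc(OCc3ccccc3)c2OC)C1
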